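A flask charged one to one cannot tell us which of its two starting materials the rate follows: if one reagent goes per target, the fractions of substrate and reagent left fall together. That is the south run, which is the flask asked about. The east run breaks the tie, with the same substrate and free catalyst but half the reagent.

| setting | south | east | flask |
|---|---|---|---|
| substrate | 0.30 M | 0.30 M | 0.30 M |
| reagent | 1 equiv | 0.50 equiv | 1.00 equiv |
| free catalyst | 0.19 mol% | 0.19 mol% | 0.19 mol% |
| remark | the very flask that is asked about, followed so far | run made earlier |  |

| run | time / h | target / % |
|---|---|---|
| south | 0.200 | 2 |
| south | 0.417 | 4 |
| south | 1.00 | 8 |
| south | 2.50 | 13 |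
| east | 0.833 | 4 |
| east | 2.00 | 10 |
| east | 4.00 | 21 |
| east | 6.00 | 30 |

(each reading ± 1.5 percentage points)

1. factor on the rate of making target when 10% of the substrate are converted if reagent is charged twice over
2. factor on the rate when 10% of the substrate are converted if free catalyst is charged at 2 mol% instead

- the numbers in the tables scatter with a standard deviation of 1.5 percentage points
- no earlier run changes the charge of free catalyst; that part of a forecast is a guess

We draw both curves from the origin, as fractions of the substrate charged. The east curve is straight within the readings:

first stretch: 10% in 2.00 h, slope 0.0500 /h
later stretch, up to the last reading: slope 0.0500 /h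

Yet at one reagent per target, 60.0% of its reagent is used by its last reading. On that count its level lies at 50.0% target, the charge of the limiting reagent, and the readings show no bend towards it.

The south curve seems to open steeper, then to kink:

chord to 2.50 h: 13% in that time, slope 0.0520 /h

That chord puts 2.17% at 0.417 h, where the reading is 4%. With a scatter of 1.5 percentage points, we call that knee unproven. The south chord passes 10% at 1.92 h, and the east run reads the same figure at 2.00 h, so by these readings the two runs reach that conversion at nearly the same time.

Our carried quantity is the reagent order, the logarithm of the factor on the rate over the logarithm of the factor on the charge, at equal conversion: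

n = ln(south slope / east slope) / ln(south charge / east charge) = 0.0566

This is a reading with a wide margin, but it lies nearer zero than one. If it holds for one doubling more, we expect a factor of 1.04. No run varies free catalyst, so we commit to no figure there.

The forecast says 0.8 for doubled reagent and 11 at 2 mol%, expecting “something that worsens with more reagent”; its first figure differs from our factor.

The simulation gives 1.00 for doubled reagent and 4.77 at 2 mol%.

    reagent + free catalyst → catalyst intermediate A (k = 36000 /M/h)
    catalyst intermediate A ⇌ by-product + catalyst intermediate B (K = 0.380 M, k = 180 /h)
    catalyst intermediate B ⇌ catalyst intermediate C (K = 1.40, k = 2600 /h)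
    substrate + catalyst intermediate C ⇌ catalyst intermediate D (K = 1.40 /M, k = 1800 /M/h)
    catalyst intermediate D ⇌ free catalyst + target (K = 0.780 M, k = 440 /h)
    2 catalyst intermediate A ⇌ resting dimer, settled at all times (K = 8800 /M)
    2 catalyst intermediate C → spent catalyst (k = 160 /M/h)

The factor 1.00 stands beside the 1.04 that our n gave. In the flask at 3.00 h, free catalyst, the form that meets reagent, is 0.304% of the catalyst charged. For the flask charged with 2 mol%, the factor on the charge of free catalyst is 10.5 and the rate factor 4.77, so the same measure reads an order in free catalyst of 0.664.

(The numbers in the tables stem from a simulated flask from invented constants; the scatter is artificial.)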